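**Retrosynthetic overview**
1. Target ⇒ last cut at the C6–benzoyl bond (ortho C‑acylation of a magnesium phenolate) ⇒ the des‑benzoyl (R)‑5,7‑dihydroxy‑8‑prenyl‑4‑phenyl‑dihydrocoumarin.
2. That bicycle ⇒ both of its rings in one flask from an acyclic keto‑dioxinone and 3‑phenylpropynal: lactone first (C4–C4a and O1–C2, chiral‑carbene Michael addition/lactonization, sets C4), then the phloroglucinol ring (C7–C8, acylketene released from the dioxinone).
3. Keto‑dioxinone ⇒ dioxinone dienolate + 5‑methylhex‑4‑enoyl chloride (brings C8 and the prenyl group).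
4. O1 is tied to the carbon next to the prenyl‑bearing carbon before the arene exists, so the 6‑benzoyl/8‑prenyl lactone regiochemistry is fixed by construction; both phenyl rings are bought.

Assumption: 5‑methylhex‑4‑enoic acid and both enantiomers of the aminoindanol N‑mesityl triazolium salt are purchased; the catalyst enantiomer named is the one expected by analogy to give (4R), and its antipode is used if the first run shows the opposite sense.

**Step 1**
Reactants: 1 5‑methylhex‑4‑enoic acid; 2 2,2,6‑trimethyl‑4H‑1,3‑dioxin‑4‑one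
Product: 4 2,2-dimethyl-6-(6-methyl-2-oxohept-5-en-1-yl)-4H-1,3-dioxin-4-one, via acid chloride 3 (not isolated)
Conditions: (COCl)2, cat. DMF, CH2Cl2, 0 °C → rt, evaporate; 2 (2.2 equiv), LiHMDS (2.2 equiv), THF, −78 °C, add crude 3, −78 → −40 °C; aq. NH4Cl
Reagents that add atoms: oxalyl chloride ClC(=O)C(=O)Cl (chlorine of 3)
Why: Vinylogous Claisen‑type C‑acylation of the lithium dienolate of the dioxinone, which reacts with acid chlorides at its exocyclic CH2 terminus, the second equivalent of dienolate taking up the more acidic proton of the product.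

**Step 2**
Reactants: 4 2,2‑dimethyl‑6‑(6‑methyl‑2‑oxohept‑5‑en‑1‑yl)‑4H‑1,3‑dioxin‑4‑one; 5 3‑phenylprop‑2‑ynal (1.1 equiv)
Product: 8 (4R)-5,7-dihydroxy-8-(3-methylbut-2-en-1-yl)-4-phenyl-3,4-dihydro-2H-chromen-2-one, via dihydropyranone 6 (not isolated), via acylketene 7 (not isolated)
Conditions: (5aR,10bS)‑aminoindanol N‑mesityl triazolium chloride (10 mol %), iPr2NEt (20 mol %), 4 Å MS, PhMe, 25 °C, 16 h; then dilute to 0.01 M, 110 °C, 2 h
Reagents that add atoms: none
Why: Proposed new method: the carbene turns ynal 5 by internal redox into the (E)‑cinnamoyl azolium, the enol of 4 adds through its only doubly activated carbon (Michael addition, or 1,2‑addition/[3,3] shift) on the face left open by the catalyst's indane wall to set C4 as R, and O‑acylation by the only ketone oxygen closes the lactone and frees the carbene (known for β‑diketones and β‑ketoesters, here extended to a keto‑dioxinone); heating then expels acetone by retro‑[4+2] to acylketene 7, whose amine‑assisted vinylogous enolization at the allylic CH2 lets that carbon attack the ketene carbon through a six‑membered transition state (the dienylketene closure that ends a Danheiser benzannulation), and tautomerization gives the phloroglucinol ring, the closest precedents being dioxinone thermolysis/ketene‑trapping–aromatization sequences.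

**Step 3**
Reactants: 8 (4R)‑5,7‑dihydroxy‑8‑(3‑methylbut‑2‑en‑1‑yl)‑4‑phenyl‑3,4‑dihydro‑2H‑chromen‑2‑one; 9 benzoyl chloride (1.05 equiv)
Product: 10 (4R)-6-benzoyl-5,7-dihydroxy-8-(3-methylbut-2-en-1-yl)-4-phenyl-3,4-dihydro-2H-chromen-2-one
Conditions: EtMgBr (2.0 equiv), Et2O–PhMe, 0 °C; then 9, PhMe, 0 → 25 °C; cold 1 M HCl
Reagents that add atoms: none
Why: Metal‑template ortho C‑acylation of a bromomagnesium phenolate with an acid chloride, in which C6 is the only free ring carbon and sits between two O–Mg groups like the central carbon of a magnesium β‑diketonate, while no free acid is present to cyclize the prenyl group onto O7, the lactone cannot move to O5 without an external nucleophile, and C4 is untouched.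

**Compound list**
1 | 5‑methylhex‑4‑enoic acid | CC(C)=CCCC(=O)O | starting material
2 | 2,2,6‑trimethyl‑4H‑1,3‑dioxin‑4‑one | CC1=CC(=O)OC(C)(C)O1 | starting material
3 | 5‑methylhex‑4‑enoyl chloride | CC(C)=CCCC(=O)Cl | intermediate
4 | 2,2‑dimethyl‑6‑(6‑methyl‑2‑oxohept‑5‑en‑1‑yl)‑4H‑1,3‑dioxin‑4‑one | CC(C)=CCCC(=O)CC1=CC(=O)OC(C)(C)O1 | intermediate
5 | 3‑phenylprop‑2‑ynal | O=CC#Cc1ccccc1 | starting material
6 | (4R)‑5‑(2,2‑dimethyl‑4‑oxo‑4H‑1,3‑dioxin‑6‑yl)‑6‑(4‑methylpent‑3‑en‑1‑yl)‑4‑phenyl‑3,4‑dihydro‑2H‑pyran‑2‑one | CC(C)=CCCC1=C(C2=CC(=O)OC(C)(C)O2)[C@@H](c2ccccc2)CC(=O)O1 | intermediate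
7 | (4R)‑6‑(4‑methylpent‑3‑en‑1‑yl)‑5‑(3‑oxoprop‑2‑enoyl)‑4‑phenyl‑3,4‑dihydro‑2H‑pyran‑2‑one | CC(C)=CCCC1=C(C(=O)C=C=O)[C@@H](c2ccccc2)CC(=O)O1 | intermediate
8 | (4R)‑5,7‑dihydroxy‑8‑(3‑methylbut‑2‑en‑1‑yl)‑4‑phenyl‑3,4‑dihydro‑2H‑chromen‑2‑one | CC(C)=CCc1c(O)cc(O)c2c1OC(=O)C[C@@H]2c1ccccc1 | intermediate
9 | benzoyl chloride | O=C(Cl)c1ccccc1 | starting material
10 | (4R)‑6‑benzoyl‑5,7‑dihydroxy‑8‑(3‑methylbut‑2‑en‑1‑yl)‑4‑phenyl‑3,4‑dihydro‑2H‑chromen‑2‑one | CC(C)=CCc1c(O)c(C(=O)c2ccccc2)c(O)c2c1OC(=O)C[C@@H]2c1ccccc1 | target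

**Totals**
Total steps: 3. Longest linear sequence: 3 (1 or 2 → 4 → 8 → 10).

**Steps most likely to fail, with fallbacks**

Step 2 (highest risk). The keto‑dioxinone may add sluggishly or with low ee. Catalyst, amine or product phenol left in the pot may also intercept ketene 7 (O‑acylation, dimerization). The only other six‑membered closure, from the C3 enolate, is disfavoured by acidity and by the bridged product. Fallback, from 4 back to 6: reverse the polarity of the lactone‑forming event and purify before heating. Knoevenagel condensation of 4 with benzaldehyde (piperidinium acetate, PhMe, Dean–Stark) gives 2,2‑dimethyl‑6‑(7‑methyl‑3‑oxo‑1‑phenylocta‑1,6‑dien‑2‑yl)‑4H‑1,3‑dioxin‑4‑one F2. Its ketone/benzylidene 1‑oxadiene then takes part in a chiral‑triazolium‑catalysed formal [4+2] (Michael addition/lactonization) with the acetate azolium enolate made from 4‑nitrophenyl acetate and DBU, giving 6 under catalyst control. After a silica filtration that removes 4‑nitrophenol and catalyst, 6 is heated (PhMe, 0.01 M, 110 °C, 5 mol % iPr2NEt) and continues through 7 to 8.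

Step 3. O‑benzoylation may compete with C‑acylation of the magnesium phenolate. Fallback, from 8 back to 10: make the O‑ester on purpose and move the acyl group photochemically. Treating 8 with 9 (1.0 equiv, pyridine, CH2Cl2, −20 °C) gives (4R)‑5‑hydroxy‑8‑(3‑methylbut‑2‑en‑1‑yl)‑2‑oxo‑4‑phenyl‑3,4‑dihydro‑2H‑chromen‑7‑yl benzoate F3, together with some (4R)‑7‑hydroxy‑8‑(3‑methylbut‑2‑en‑1‑yl)‑2‑oxo‑4‑phenyl‑3,4‑dihydro‑2H‑chromen‑5‑yl benzoate F4. Irradiating the mixture (254 nm, MeCN, rt) effects a photo‑Fries 1,3‑acyl shift. C6 is the only open ortho position of either ester, so both converge on 10 without any acid.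

Step 1. The base can convert acid chloride 3 into a ketene, and product 4 quenches the dienolate, so yields may be modest. Fallback, from 2 back to 4: replace the acylation by a C‑alkylation. The lithium dienolate of 2 (LiHMDS, THF, −78 °C) is acetylated with acetyl chloride to 2,2‑dimethyl‑6‑(2‑oxopropyl)‑4H‑1,3‑dioxin‑4‑one F1. Its dianion (LDA, 2.1 equiv, THF, −78 → −20 °C) is alkylated at the terminal methyl carbon with 1‑bromo‑3‑methylbut‑2‑ene to give 4, so 1 and 3 are no longer needed.

**Further compounds**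
F1 | step 1 | 2,2‑dimethyl‑6‑(2‑oxopropyl)‑4H‑1,3‑dioxin‑4‑one | CC(=O)CC1=CC(=O)OC(C)(C)O1
F2 | step 2 | 2,2‑dimethyl‑6‑(7‑methyl‑3‑oxo‑1‑phenylocta‑1,6‑dien‑2‑yl)‑4H‑1,3‑dioxin‑4‑one | CC(C)=CCCC(=O)C(=Cc1ccccc1)C1=CC(=O)OC(C)(C)O1
F3 | step 3 | (4R)‑5‑hydroxy‑8‑(3‑methylbut‑2‑en‑1‑yl)‑2‑oxo‑4‑phenyl‑3,4‑dihydro‑2H‑chromen‑7‑yl benzoate | CC(C)=CCc1c(OC(=O)c2ccccc2)cc(O)c2c1OC(=O)C[C@@H]2c1ccccc1
F4 | step 3 | (4R)‑7‑hydroxy‑8‑(3‑methylbut‑2‑en‑1‑yl)‑2‑oxo‑4‑phenyl‑3,4‑dihydro‑2H‑chromen‑5‑yl benzoate | CC(C)=CCc1c(O)cc(OC(=O)c2ccccc2)c2c1OC(=O)C[C@@H]2c1ccccc1
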